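Counted in units of starting material, the charge of this closed flask is conserved, so what side product B takes is lost to target and side product A together.

| flask | starting material | partner | time |
|---|---|---|---|
| Wednesday's | 20 mM | 2.80 equiv | 40 s |
| Tuesday's | 20 mM | 0.700 equiv | 40 s |
| Saturday's | 20 mM | 1.40 equiv | 40 s |

    starting material + partner → target (k1 = 9.4 /M/s)
    starting material → side product A (k2 = 0.086 /s)
    2 starting material → side product B (k3 = 17 /M/s)
    partner → decomposed reagent (k4 = 0.019 /s)

- which of the two there is more of at the end, counted by the starting material in each, Wednesday's (target / side product B)
- which of the two there is more of at the end, counted by the starting material in each, Tuesday's (target / side product B)
- which of the two there is more of at the end, counted by the starting material in each, Saturday's (target / side product B)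
- final target, as a percentage of the starting material charged, in Wednesday's
- final target, as a percentage of the starting material charged, in Tuesday's
- final target, as a percentage of the starting material charged, in Saturday's

- percent here means starting material units held: one side product B counts as two
- a step written with two of one species runs at k times the square of its concentration and takes two of it each time
- run time (Wednesday's): 40 s

Two chemists dispute Saturday's flask. The first reads it at the first instant: with [partner] at 28.0 mM and [starting material] at 20 mM, coupling draws 0.39 of what the step to side product B draws, and target gets 25.6% of the starting material consumed. The second reads the tail: as [starting material] falls, the second-order loss fades and the target share, at the charged [partner], climbs toward 75.4%. She holds that the run passes from one end to the other.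

I join the two ends. With [partner] held, coupling is pseudo-first-order, with frequency c, its rate constant times [partner]. Adding the rate constant of the step to side product A gives the first-order loss l. The second-order loss at the charge is q, 2 times the constant of the step to side product B times the charged [starting material]. I integrate to zero [starting material], since the run of 40 s is longer than 8.1 s, the half-life by the step to side product A alone. Then, with D = q/l, side product B holds 1 − ln(1+D)/D, and target holds c/l times ln(1+D)/D. The first chemist's factor is 1/(1+D), the second's is 1.

Coupling consumes partner, so I take [partner] as its charge less half the target of a first pass at the charge. I drop the partner's decay, which at Saturday's start draws 0.10 of what coupling draws. Saturday's first pass gives 41.8%, so [partner] is 23.8 mM, and the loss number, second-order over first-order loss, is 2.19. That gives Saturday's target 38.2% and side product B 47.1%, so more side product B. Wednesday's, at 50.2 mM, has D = 1.22, target 55.3% and side product B 34.6%, so more target. Tuesday's, at 11.3 mM, has D = 3.54, target 23.6% and side product B 57.3%, so more side product B.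

The forecast takes the second chemist's side, summing “In each slice, the fraction going to target” as [starting material] falls. It gives target 55.4%, 23.4% and 38.3% for Wednesday's, Tuesday's and Saturday's, with more target, side product B and side product B.

The simulation gives target 55.3%, 23.2% and 38.0% in that order, with more target, side product B and side product B, so the forecast holds and Saturday's first-instant 25.6% falls short. Removing the step from partner to decomposed reagent changes Wednesday's target by at most 0.5 percentage points. Saturday's D of 2.19 puts 53.0% in target and side product A together, and that flask ends with 53.3%. The first chemist keeps the region of D far below 1, where her factor and ln(1+D)/D meet; Wednesday's D is 1.22, above it.

Saturday's neighbour with 2.40 equiv of partner has [partner] at 42.6 mM and D = 1.40, less than Saturday's 2.19, so I reckon target 51.5% and side product B 37.5%. The computed neighbour gives target 51.4% and side product B 37.1%.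

All constants are those of an exercise; no experiment stands behind them.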